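**Strategy.** The nine-membered ring is disconnected between cyclobutane carbon C9 and spiro carbon C8 (caryophyllane numbering), with C8 handled as a ketone. In the decisive step SmI2 turns a cyclobutyl iodide into a C9 organosamarium that attacks the carbonyl (C8) of a γ-lactone whose ring oxygen is the C5 oxygen. This exploits the 1,4-relationship of the C5 hydroxyl and C8 across C6–C7 of the nine-membered ring: one operation closes the bicyclo[7.2.0]undecene and releases the allylic alcohol, without protecting groups. The precursor is a (Z)-alkenyl γ-butyrolactone carrying a 4-iodo-2,2-dimethylcyclobutyl group. Methylenation and a Knoevenagel/hetero-Diels–Alder reaction with syncarpic acid and isovaleraldehyde then build the spiro dihydropyran.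

Key step: step 9

Numbering used: C1/C9 are the cyclobutane ring-fusion carbons (C1 bears C2, C9 bears C8), C10 the cyclobutane CH2, C11 the CMe2 carbon, C3=C4 the ring alkene, C5 the carbinol, C8 the spiro carbon, C15 the pyran CH2, C16 the isobutyl-bearing CH.

Assumption: syncarpic acid is taken as purchasable; the C9 carbinol and iodide are carried as epimer mixtures because C9 passes through a configurationally labile organometal.

**Step 1**
Reactants: 1 3,3-dimethylcyclobutan-1-one; 2 RAMP, (R)-1-amino-2-(methoxymethyl)pyrrolidine
Product: 3 RAMP hydrazone of 3,3-dimethylcyclobutanone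
Conditions: neat, 4 Å MS, 60 °C
Reagents that add atoms: none
Why: Condensation of the unhindered cyclobutanone with the N-amino group gives the hydrazone (RAMP-hydrazone formation); the ketone is symmetric, so one hydrazone forms and no stereocenter is created.

**Step 2**
Reactants: 4 but-2-yn-1-ol
Product: 5 (Z)-3-iodobut-2-en-1-ol
Conditions: Red-Al, Et2O, 0 °C → rt; then I2, THF, −78 °C → 0 °C
Reagents that add atoms: iodine, II
Why: Hydroxyl-directed trans-hydroalumination places aluminium on C3 cis to the CH2O group and iodinolysis with retention should give the Z-vinyl iodide (hydroalumination–iodination), which fixes the later C3=C4 geometry.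

**Step 3**
Reactants: 5 (Z)-3-iodobut-2-en-1-ol
Product: 6 (Z)-1-bromo-3-iodobut-2-ene
Conditions: CBr4, PPh3, CH2Cl2, 0 °C
Reagents that add atoms: carbon tetrabromide, BrC(Br)(Br)Br
Why: Appel bromination converts the primary allylic alcohol by SN2 displacement of the alkoxyphosphonium ion without touching the vinyl iodide or the alkene geometry.

**Step 4**
Reactants: 3 RAMP hydrazone of 3,3-dimethylcyclobutanone; 6 (Z)-1-bromo-3-iodobut-2-ene
Product: 7 RAMP hydrazone of (S)-2-[(Z)-3-iodobut-2-en-1-yl]-3,3-dimethylcyclobutan-1-one
Conditions: LDA, THF, 0 °C; then 6, −100 °C → −20 °C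
Reagents that add atoms: none
Why: RAMP-hydrazone alkylation: the chelated lithium azaenolate is alkylated (SN2) on the face dictated by the methoxymethylpyrrolidine, which should set C1 as (S) (the sense established for cyclic ketones, where SAMP gives R and RAMP gives S), while the hydrazone keeps C9 masked.

**Step 5**
Reactants: 7 alkylated RAMP hydrazone; 8 methyl 4-oxobutanoate
Product: 9 RAMP hydrazone of (5R)-5-{(2Z)-4-[(1S)-2,2-dimethyl-4-oxocyclobutyl]but-2-en-2-yl}dihydrofuran-2(3H)-one
Conditions: CrCl2 (3 equiv), chiral oxazoline–sulfonamide ligand (enantiomer selected for the 5R carbinol), Et3N, NiCl2 (cat.), THF, rt; aq. sodium serinate; then PPTS (cat.), CH2Cl2, rt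
Reagents that add atoms: none
Why: Nozaki–Hiyama–Kishi coupling: the alkenylchromium(III) species forms with retention of the Z geometry and adds only to the aldehyde (ester and hydrazone inert), the chiral ligand on chromium selecting the aldehyde face to set C5 as (R), after which the γ-hydroxy ester lactonises.

**Step 6**
Reactants: 9 lactone RAMP hydrazone
Product: 10 (5R)-5-{(2Z)-4-[(1S)-2,2-dimethyl-4-oxocyclobutyl]but-2-en-2-yl}dihydrofuran-2(3H)-one
Conditions: sat. aq. oxalic acid, Et2O, rt
Reagents that add atoms: water, O
Why: Mild two-phase hydrazone hydrolysis should release the cyclobutanone and the auxiliary without epimerising the α-stereocenter C1 and without opening the lactone.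

**Step 7**
Reactants: 10 keto lactone
Product: 11 (5R)-5-{(2Z)-4-[(1S)-4-hydroxy-2,2-dimethylcyclobutyl]but-2-en-2-yl}dihydrofuran-2(3H)-one (carbinol epimers)
Conditions: NaBH4, MeOH, −20 °C
Reagents that add atoms: none
Why: Hydride reduction of the strained cyclobutanone is chemoselective over the γ-lactone; the new carbinol centre C9 is inconsequential because it becomes an organometal in step 9.

**Step 8**
Reactants: 11 cyclobutanol lactone
Product: 12 (5R)-5-{(2Z)-4-[(1S)-4-iodo-2,2-dimethylcyclobutyl]but-2-en-2-yl}dihydrofuran-2(3H)-one (iodide epimers)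
Conditions: I2, PPh3, imidazole, toluene, 60 °C
Reagents that add atoms: iodine, II
Why: Garegg–Samuelsson (Appel-type) iodination replaces the secondary hydroxyl by iodide through SN2 displacement of the alkoxyphosphonium ion; the C9 configuration is irrelevant.

**Step 9**
Reactants: 12 iodo lactone
Product: 14 (1R,5R,9S,Z)-5-hydroxy-4,11,11-trimethylbicyclo[7.2.0]undec-3-en-8-one (in equilibrium with its bridged hemiketal), via bridged samarium hemiketalate 13 (not isolated)
Conditions: SmI2 (2.6 equiv), Fe(dbm)3 (3 mol %), THF, −30 °C → rt, slow addition of 12 (final 0.01 M); then NaOMe (0.2 equiv), MeOH, rt; aq. NH4Cl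
Reagents that add atoms: none
Why: SmI2 reduces the C–I bond to the cyclobutyl radical and then to the C9 organosamarium(III), which adds to the lactone carbonyl C8 to give the oxygen-bridged hemiketalate 13; on work-up the bridge opens, so the C5–O–C8 lactone is traded for the C8–C9 bond and the free C5 hydroxyl (intramolecular Barbier-type nucleophilic acyl substitution, a known way to expand lactones into eight- and nine-membered carbocycles). The nine-membered carbocycle closes by exo attack on the C=O group through an eight-membered array (C9–C1–C2–C3=C4–C5–O–C8) in which the cyclobutane, the Z-alkene and the lactone leave only three freely rotating bonds. C9 is the only new stereocenter: the labile organosamarium may close to either ring fusion, and because C9–H is then α to the C8 ketone, methoxide equilibration should deliver the trans-fused (1R,9S) isomer, the more stable fusion of the caryophyllane 4/9 system, under control of the fixed C1 centre. The step needs reduction of the alkyl iodide in the presence of the lactone and a single addition; lactones are inert to SmI2 in THF and the samarium hemiketalate persists until work-up, which blocks over-addition and ketone reduction. C1, C5 and the Z-alkene are not touched.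

**Step 10**
Reactants: 14 hydroxy ketone
Product: 15 (1R,5R,9S,Z)-4,11,11-trimethyl-8-methylidenebicyclo[7.2.0]undec-3-en-5-ol
Conditions: Ph3PCH3Br, KOtBu (4 equiv each), THF, 0 → 50 °C
Reagents that add atoms: methyltriphenylphosphonium bromide, C[P+](c1ccccc1)(c1ccccc1)c1ccccc1.[Br-]
Why: Wittig methylenation: the excess basic ylide shifts the hemiketal/hydroxy ketone equilibrium to the keto alkoxide and olefinates C8 under non-acidic conditions that avoid transannular etherification; no stereocenter is formed.

**Step 11**
Reactants: 15 diene alcohol; 16 syncarpic acid; 17 isovaleraldehyde (3-methylbutanal)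
Product: 19 Tomentodione O, via alkylidene trione heterodiene 18 (not isolated)
Conditions: ethylenediammonium diacetate (10 mol %), 4 Å MS, toluene, rt → 70 °C
Reagents that add atoms: none
Why: Domino Knoevenagel/inverse-electron-demand hetero-Diels–Alder reaction: 16 and 17 condense to heterodiene 18, whose enone oxygen bonds to the more substituted alkene carbon C8 and whose alkylidene carbon bonds to the CH2 terminus; addition to the alkene face turned away from the cyclobutane, with the C7 methylene endo and the bulky cyclobutane exo, is expected to set C8 (S) and C16 (R) under substrate control.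

**Compound list**
1 | 3,3-dimethylcyclobutan-1-one | CC1(C)CC(=O)C1 | starting material
2 | RAMP, (R)-1-amino-2-(methoxymethyl)pyrrolidine | COC[C@H]1CCCN1N | starting material
3 | (R)-N-(3,3-dimethylcyclobutylidene)-2-(methoxymethyl)pyrrolidin-1-amine | COC[C@H]1CCCN1N=C1CC(C)(C)C1 | intermediate
4 | but-2-yn-1-ol | CC#CCO | starting material
5 | (Z)-3-iodobut-2-en-1-ol | C/C(I)=C/CO | intermediate
6 | (Z)-1-bromo-3-iodobut-2-ene | C/C(I)=C/CBr | intermediate
7 | RAMP hydrazone of (S)-2-[(Z)-3-iodobut-2-en-1-yl]-3,3-dimethylcyclobutan-1-one | C/C(I)=C/C[C@@H]1C(=NN2CCC[C@@H]2COC)CC1(C)C | intermediate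
8 | methyl 4-oxobutanoate | COC(=O)CCC=O | starting material
9 | RAMP hydrazone of keto lactone 10 | C/C(=C/C[C@@H]1C(=NN2CCC[C@@H]2COC)CC1(C)C)[C@H]1CCC(=O)O1 | intermediate
10 | (5R)-5-{(2Z)-4-[(1S)-2,2-dimethyl-4-oxocyclobutyl]but-2-en-2-yl}dihydrofuran-2(3H)-one | C/C(=C/C[C@@H]1C(=O)CC1(C)C)[C@H]1CCC(=O)O1 | intermediate
11 | (5R)-5-{(2Z)-4-[(1S)-4-hydroxy-2,2-dimethylcyclobutyl]but-2-en-2-yl}dihydrofuran-2(3H)-one, carbinol epimers | C/C(=C/C[C@@H]1C(O)CC1(C)C)[C@H]1CCC(=O)O1 | intermediate
12 | (5R)-5-{(2Z)-4-[(1S)-4-iodo-2,2-dimethylcyclobutyl]but-2-en-2-yl}dihydrofuran-2(3H)-one, iodide epimers | C/C(=C/C[C@@H]1C(I)CC1(C)C)[C@H]1CCC(=O)O1 | intermediate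
13 | bridged hemiketal of 14 (10-oxabicyclo[5.2.1]decene core fused to the cyclobutane), present as its samarium(III) alkoxide, drawn protonated, C9 epimers | C/C1=C/C[C@@H]2C(CC2(C)C)C2(O)CC[C@H]1O2 | intermediate
14 | (1R,5R,9S,Z)-5-hydroxy-4,11,11-trimethylbicyclo[7.2.0]undec-3-en-8-one | C/C1=C/C[C@@H]2[C@H](CC2(C)C)C(=O)CC[C@H]1O | intermediate
15 | (1R,5R,9S,Z)-4,11,11-trimethyl-8-methylidenebicyclo[7.2.0]undec-3-en-5-ol | C/C1=C/C[C@@H]2[C@H](CC2(C)C)C(=C)CC[C@H]1O | intermediate
16 | syncarpic acid, 2,2,4,4-tetramethylcyclohexane-1,3,5-trione | CC1(C)C(=O)CC(=O)C(C)(C)C1=O | starting material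
17 | isovaleraldehyde, 3-methylbutanal | CC(C)CC=O | starting material
18 | 2,2,4,4-tetramethyl-6-(3-methylbutylidene)cyclohexane-1,3,5-trione | CC(C)CC=C1C(=O)C(C)(C)C(=O)C(C)(C)C1=O | intermediate
19 | Tomentodione O | C/C1=C/C[C@@H]2[C@H](CC2(C)C)[C@]2(CC[C@H]1O)C[C@@H](CC(C)C)C1=C(O2)C(C)(C)C(=O)C(C)(C)C1=O | target

**Count**
Total step count: 11. Longest linear sequence: 10 steps (steps 2–11, from but-2-yn-1-ol).

**Steps most likely to fail**

Step 9. The cyclobutyl radical or organosamarium may be quenched by hydrogen abstraction or protonation before the medium-ring acyl substitution, giving de-iodinated lactone. The fallback uses a stabilised carbanion instead of the organosamarium. It sets out from 12: displacement with sodium benzenesulfinate (DMF, 70 °C) should give the phenyl sulfone F1. LDA (1.1 equiv, THF, −78 °C → rt, 0.01 M) generates the α-sulfonyl carbanion, fed by proton transfer from the lactone enolate, and this acylates on the lactone to give the ring-expanded β-keto sulfone F2. SmI2 (THF/MeOH, −78 °C) removes the sulfonyl group and NaOMe/MeOH equilibrates C9, which comes back to the route at 14.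

Step 11. Facial or endo/exo selectivity of the cycloaddition on the flexible nine-membered ring may be poor, so that C8/C16 epimers form. The fallback changes the oxidation level of the dienophile and resets C5 by reagent control. It sets out from 15: MnO2 (CH2Cl2, rt) oxidises the allylic alcohol to the dienone F3, whose sp2 C5 changes the ring conformation. The same Knoevenagel/hetero-Diels–Alder reaction with 16 and 17 should give the 5-oxo adduct F4. (S)-Me-CBS/catecholborane (toluene, −78 °C) then reduces the enone carbonyl to the (5R) alcohol, arriving at 19.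

Step 5. Control of the aldehyde face by the chromium ligand may be insufficient, giving C5 epimers that are hard to separate because C5 is remote from C1. The fallback replaces asymmetric addition by reagent-controlled reduction. It sets out from 7: an achiral Nozaki–Hiyama–Kishi coupling (CrCl2, cat. NiCl2, DMF) with tert-butyl 4-oxobutanoate should give the hydroxy ester F5 as C5 epimers. MnO2 gives the Z-enone F6, and (S)-Me-CBS/catecholborane sets (5R) in the alcohol F7. Camphorsulfonic acid (cat., toluene, 60 °C) closes the lactone with loss of isobutene, coming back to the route at 9.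

**Further compounds**
F1 | step 9 | (5R)-5-{(2Z)-4-[(1S)-2,2-dimethyl-4-(phenylsulfonyl)cyclobutyl]but-2-en-2-yl}dihydrofuran-2(3H)-one, C9 epimers | C/C(=C/C[C@@H]1C(CC1(C)C)S(=O)(=O)c1ccccc1)[C@H]1CCC(=O)O1
F2 | step 9 | (1S,5R,Z)-5-hydroxy-4,11,11-trimethyl-9-(phenylsulfonyl)bicyclo[7.2.0]undec-3-en-8-one, C9 epimers | C/C1=C/C[C@@H]2C(CC2(C)C)(S(=O)(=O)c2ccccc2)C(=O)CC[C@H]1O
F3 | step 11 | (1R,9S,Z)-4,11,11-trimethyl-8-methylidenebicyclo[7.2.0]undec-3-en-5-one | C/C1=C/C[C@@H]2[C@H](CC2(C)C)C(=C)CCC1=O
F4 | step 11 | 5-oxo analogue of Tomentodione O | C/C1=C/C[C@@H]2[C@H](CC2(C)C)[C@]2(CCC1=O)C[C@@H](CC(C)C)C1=C(O2)C(C)(C)C(=O)C(C)(C)C1=O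
F5 | step 5 | RAMP hydrazone of tert-butyl (5Z)-7-[(1S)-2,2-dimethyl-4-oxocyclobutyl]-4-hydroxy-5-methylhept-5-enoate, C4-carbinol epimers | C/C(=C/C[C@@H]1C(=NN2CCC[C@@H]2COC)CC1(C)C)C(O)CCC(=O)OC(C)(C)C
F6 | step 5 | RAMP hydrazone of tert-butyl (5Z)-7-[(1S)-2,2-dimethyl-4-oxocyclobutyl]-5-methyl-4-oxohept-5-enoate | C/C(=C/C[C@@H]1C(=NN2CCC[C@@H]2COC)CC1(C)C)C(=O)CCC(=O)OC(C)(C)C
F7 | step 5 | RAMP hydrazone of tert-butyl (4R,5Z)-7-[(1S)-2,2-dimethyl-4-oxocyclobutyl]-4-hydroxy-5-methylhept-5-enoate | C/C(=C/C[C@@H]1C(=NN2CCC[C@@H]2COC)CC1(C)C)[C@@H](CCC(=O)OC(C)(C)C)O
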